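Monday's flask took 0.850 mM of nucleophile where Friday's took 0.650 mM, and I asked what that bought.

- Friday's: electrophile 0.50 mM; nucleophile 0.650 mM; solid base 0.150 mM; time 40 s
- Monday's: electrophile 0.50 mM; nucleophile 0.850 mM; solid base 0.150 mM; time 40 s
    solid base ⇌ free base, rate k1*(cs1 - [free base]) while solid is left; crystals form when [free base] > cs1 (cs1 = 0.47 mM, k1 = 0.0253 s⁻¹)
    electrophile + target → side product (k2 = 35.6 M⁻¹ s⁻¹)
    nucleophile + acid set free ⇌ protonated nucleophile, settled at all times (K3 = 5.7 × 10⁵ M⁻¹)
    acid set free + free base ⇌ salt of the base, settled at all times (K4 = 2.5 × 10⁷ M⁻¹)
    electrophile + nucleophile ⇌ acid set free + target (K5 = 4.7, k5 = 140 M⁻¹ s⁻¹)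
- part of the electrophile that has reacted at the end, Friday's
- part of the electrophile that has reacted at the end, Monday's
- what raising the concentration of nucleophile from its lowest to its highest value here does to the part of the electrophile that has reacted (changes below 5 percentage points count as none) (it falls / it rises / no change)
- a species is counted by the electrophile in it: one side product counts as two
- given per volume of solution although it is solid: solid base
- at the start none of the solid base is in solution
- run time (Friday's): 40 s

Each turn of step 5 frees one acid. Free base binds acid more strongly than nucleophile does, so I let the base take the first 0.150 mM; every later acid costs a second nucleophile. On Friday's charge, the equilibrium constant of step 3 times [nucleophile] came to 370, so I took free acid as small against bound acid and dropped the way back. That gave a limiting-reagent count: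

demand = 2 × electrophile charge − solid base charge = 0.850 mM

I call this the nucleophile demand. Friday's stood 0.200 mM short of it, and Monday's met it. The ceilings on step 5 followed:

Friday's: (nucleophile + solid base)/2 = 0.400 mM
Monday's: 0.500 mM, the whole electrophile charge

Step 2 takes one more electrophile per side product. Since [electrophile] + [target] stays within the charge, their product stays within its value at an even split:

extra electrophile ≤ k2 (charge/2)² t = 0.0890 mM

For a floor I gave the base no credit, two nucleophiles per turn from the start, and no step 2:

Friday's 61.5 %; Monday's 76.3 %

For Friday's roof I integrated step 5 with the base present at once. One nucleophile per turn lasted 4.49 s, then two, which reached 0.364 mM. With the step 2 allowance, that put Friday's at 90.6 % or below. Monday's roof stayed the charge itself, 100 %.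

The forecast gave 81 % (76 % to 86 %) and 92 % (87 % to 96 %), and said it rises, the remaining acid “using up about two nucleophiles per electrophile and slowing Friday's run as free nucleophile runs low”. Both numbers lay inside my brackets.

The simulation gave 81.4 % and 90.5 %: it rises, by 9 percentage points.

Target plus side product counted once gives step 5's turnover: 69.9 % on Friday's, under the 80.0 % ceiling. A neighbour flask, like Monday's but charged with 0.34 mM of nucleophile, stood 0.510 mM short of the demand. Its ceiling reckons to 0.245 mM, or 49.0 % of the electrophile, and 66.8 % with the step 2 allowance. That neighbour flask reacted to 57.8 %, with step 5's turnover at 46.4 %, and unreacted electrophile held the most of the charge at 42.2 %.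

Its constants stand for no real mixture, and the outcome is calculated.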